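The numbers in the tables stem from a simulated flask on assumed constants, and the scatter is random.

The trap in these readings is a straight line: target climbs roughly along one in the earlier runs, within their scatter, and you may be tempted to stretch that line across a long tank, where the mixture sits at outlet composition and not at the charge.

all flasks: starting material 0.050 M; free catalyst 5 mol%
- north-west: coupling partner 1.1 equiv; added ligand 11 mM; run made earlier
- south: coupling partner 0.55 equiv; added ligand 11 mM; run made earlier
- north-east: coupling partner 0.83 equiv; added ligand 11 mM; run made earlier
- east: coupling partner 1.1 equiv; added ligand 5.5 mM; run made earlier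
- Saturday's: coupling partner 1.10 equiv; added ligand 11 mM; one stirred flow tank at steady state, fed with the mixture as stated, mean residence time 4.0 h
- Wednesday's: coupling partner 1.10 equiv (fed, over 4.00 h); added ligand 11 mM; all but coupling partner at the start; coupling partner goes in evenly over 4.00 h, the run ends at 4.0 h; time 4.0 h
- Monday's: coupling partner 1.10 equiv; added ligand 11 mM; one stirred flow tank at steady state, fed with the mixture as stated, mean residence time 20.0 h
- Friday's: coupling partner 1.10 equiv; added ligand 11 mM; a closed flask charged with all of it at once and left for 4.0 h; time 4.0 h

- north-west (time / h: target / %, starting material / %): 0.133: 0, 99.2; 0.333: 0.7, 99.6; 0.667: 0.7, 99.9; 1.00: 1.2, 98.9; 1.33: 1.4, 98.0; 2.00: 2.5, 97.8; 2.50: 2.5, 97.0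
- south (time / h: target / %, starting material / %): 0.500: 0.5, 99.6; 1.00: 0.4, 99.2; 1.50: 1.4, 99.1; 2.50: 1.1, 98.4; 3.00: 0.6, 97.6; 4.00: 3.3, 97.3
- north-east (time / h: target / %, starting material / %): 0.200: 0, 100.6; 0.667: 0.5, 99.9; 1.00: 1.0, 99.2; 1.50: 1.0, 98.3; 2.50: 1.5, 97.9; 3.00: 2.8, 96.9; 4.00: 2.9, 95.5
- east (time / h: target / %, starting material / %): 0.333: 0.3, 99.8; 1.00: 1.1, 99.4; 2.00: 2.8, 97.6; 3.00: 3.2, 95.2; 4.00: 5.2, 94.5

(standard deviation of a reading: 0.5 percentage points)

- the stated concentrations are those of everything mixed, before any reaction; amounts are the same in each set-up
- the feed brings no volume worth counting
- the earlier runs were made in a closed, stirred flask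

1. the set-up with the highest amount of target at the outlet or at the end, in percent of the starting material put in ("none" if the first two lie within 2 percentage points) (Saturday's / Wednesday's / Monday's / Friday's / none)
2. amount of target at the outlet or at the end, in percent of the starting material put in, Saturday's
3. amount of target at the outlet or at the end, in percent of the starting material put in, Wednesday's
4. amount of target at the outlet or at the end, in percent of the starting material put in, Monday's
5. amount of target at the outlet or at the end, in percent of the starting material put in, Friday's

The north-west run has the charge of the new flasks, and its last reading gives the charge pace, 0.0100 h⁻¹, the fraction of the charge turned into target per hour while the mixture is still close to as charged. One reading scatters by 0.5 percentage points, so treat it as rough. Pace times time is the Damköhler number, D.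

Now take two extremes for Monday's tank. If the rate held at the charge pace, the outlet would show D itself, 20.0%. If the rate fell with both reagents, and you treat the charge as symmetric, equimolar, then target equals D times the square of the unreacted fraction, which gives 14.6%.

I expect the real tank between them. The south run, at half the partner, lost starting material at 0.00675 h⁻¹ by its last reading, less than the 0.0120 h⁻¹ of the north-west run, so the readings suggest that the rate follows the partner. But the earlier runs end with 94.5% of starting material or more, so they say little about its order. I would say 17.3% for Monday's.

At 4.0 h D is 4.00% and the symmetric extreme for a tank gives 3.71%, so expect close to D from Saturday's tank and from Friday's flask. Wednesday's partner averages half its full amount, which gives about 2.00%. Monday's lower extreme already stands above these estimates.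

The forecast named Monday's, with 3.8% for Saturday's, 2% for Wednesday's, 14% for Monday's and 4% for Friday's, on the ground that “Monday's wins simply through longer residence time”.

The flasks give 4.31% for Saturday's, 2.17% for Wednesday's, 19.0% for Monday's and 4.42% for Friday's, so Monday's is best.

    catalyst intermediate C → free catalyst + target (k = 0.283 min⁻¹)
    starting material + catalyst intermediate B ⇌ catalyst intermediate C (K = 7.80 M⁻¹, k = 1.96 M⁻¹ min⁻¹)
    free catalyst + added ligand ⇌ idle complex (K = 130 M⁻¹, k = 2.55 M⁻¹ min⁻¹)
    coupling partner + free catalyst ⇌ catalyst intermediate A (K = 15.0 M⁻¹, k = 105 M⁻¹ min⁻¹)
    catalyst intermediate A ⇌ catalyst intermediate B (K = 2.90, k = 0.0177 min⁻¹)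

Monday's outlet lies inside your two extremes, and that tank is at steady state. Friday's flask and Wednesday's fed flask are not at rest at 4.0 h: Friday's still holds 95.5% of its starting material, Wednesday's 97.8%. Left until 40.0 h, Wednesday's reaches 36.1%, so beyond 4.0 h it averages 0.00943 h⁻¹, close to the charge pace read from the north-west run. Even then, 63.9% of the charge has not become target.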